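**Retrosynthetic overview**

1. Numbering: ester carbon = C1; ring A = C8–C12 (C9 carbonyl, C10–Br, C12 quaternary); octenyl chain = C13–C20. The C7=C8 bond is opened by aldol condensation into bromo hydroxy enone 20 and enal ester 23; the C12 acetate goes on last.
2. Feature on which the plan rests: in ring A, C10 carries the bromine and lies between the C9 carbonyl and C11. C10 is therefore removed as dibromocarbene, leaving silyl enol ether 14 of a cyclobutanone made of C8, C9, C11 and C12.
3. In that cyclobutanone (12), C8 and C11 are enantiotopic, so the C12 configuration is set by enantioselective deprotonation. The C14=C15 Z-alkene is carried as an alkyne until after the carbene step.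
4. Ketone 12 is unmasked from spiro-dithiane cyclobutanol 10, built from 1,3-dithiane and the 2-substituted epichlorohydrin 5, which comes from 3-chloro-2-(chloromethyl)prop-1-ene and hept-1-yne.
5. Ring order: the four-membered ring is closed first (step 3) and expanded by one carbon to ring A (step 7); no other ring is formed.

Key step: step 7

Assumption: the sense of induction of LiN[CH(CH3)Ph]2 on ketone 12 is not established; the route is written with the (R,R)-amide, and the (S,S)-amide is used instead if the (R)-enol ether is found to predominate.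

Remark: the C12 descriptor is S up to 26 and R in 27 and 28 only because C8 outranks C11 once it is sp2; the arrangement in space is unchanged.

**Route**

Step 1
Reactants: 1 3-chloro-2-(chloromethyl)prop-1-ene; 2 hept-1-yne
Product: 4 2-(chloromethyl)dec-1-en-4-yne, via hept-1-yn-1-ylmagnesium chloride 3 (not isolated)
Conditions: 2, i-PrMgCl, THF, 0 °C to rt; then CuCl (5 mol %), 1 (3 equiv), THF, 0 to 40 °C
Reagents that add atoms: none
Why: Copper-catalysed coupling of an alkynyl Grignard reagent with an allylic chloride gives the skipped enyne, SN2 and SN2′ attack leading to the same product in this symmetrical dichloride and the excess of 1 holding back a second substitution.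

Step 2
Reactants: 4 2-(chloromethyl)dec-1-en-4-yne
Product: 5 2-(chloromethyl)-2-(oct-2-yn-1-yl)oxirane (racemic)
Conditions: mCPBA, NaHCO3, CH2Cl2, 0 °C to rt
Reagents that add atoms: 3-chloroperoxybenzoic acid, OOC(=O)c1cccc(Cl)c1
Why: Prilezhaev epoxidation takes the 1,1-disubstituted alkene and leaves the much less nucleophilic alkyne untouched.

Step 3
Reactants: 5 2-(chloromethyl)-2-(oct-2-yn-1-yl)oxirane; 6 1,3-dithiane
Product: 10 2-(oct-2-yn-1-yl)-5,9-dithiaspiro[3.5]nonan-2-ol, via 2-lithio-1,3-dithiane 7 (not isolated), via lithium chlorohydrin alkoxide 8 (not isolated), via C-lithiated chlorohydrin alkoxide 9 (not isolated)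
Conditions: 6, n-BuLi, THF, −30 °C; 5, −78 to −20 °C; n-BuLi, −40 °C to rt; H2O
Reagents that add atoms: none
Why: Corey–Seebach dithiane chemistry, in which 7 opens the epoxide at its CH2 terminus and, after a second metalation at the carbon between the two sulfurs, the carbanion displaces the neighbouring chloride in a 4-exo-tet closure helped by the gem-disubstituted centre (Thorpe–Ingold effect), so that no intermolecular SN2 at a neopentyl-type carbon is needed and the alternative path through a re-closed epoxide ends in the same cyclobutanol.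

Step 4
Reactants: 10 2-(oct-2-yn-1-yl)-5,9-dithiaspiro[3.5]nonan-2-ol
Product: 11 tert-butyldimethyl{[2-(oct-2-yn-1-yl)-5,9-dithiaspiro[3.5]nonan-2-yl]oxy}silane
Conditions: t-BuMe2SiOTf, 2,6-lutidine, CH2Cl2, 0 °C to rt
Reagents that add atoms: tert-butyldimethylsilyl trifluoromethanesulfonate, CC(C)(C)[Si](C)(C)OS(=O)(=O)C(F)(F)F
Why: Silylation of a hindered tertiary alcohol calls for the silyl triflate, to which the dithiane and the alkyne are inert, and the ether blocks retro-aldol opening of the later β-oxygenated cyclobutanone.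

Step 5
Reactants: 11 tert-butyldimethyl{[2-(oct-2-yn-1-yl)-5,9-dithiaspiro[3.5]nonan-2-yl]oxy}silane
Product: 12 3-[(tert-butyldimethylsilyl)oxy]-3-(oct-2-yn-1-yl)cyclobutan-1-one
Conditions: MeI, CaCO3, MeCN/H2O (4:1), 50 °C
Reagents that add atoms: water, O
Why: Alkylative dithiane hydrolysis (S-methylation, thionium ion, capture by water) runs under buffered, non-oxidising conditions that spare the alkyne and the silyl ether.

Step 6
Reactants: 12 3-[(tert-butyldimethylsilyl)oxy]-3-(oct-2-yn-1-yl)cyclobutan-1-one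
Product: 14 tert-butyldimethyl{[(1S)-1-(oct-2-yn-1-yl)-3-[(trimethylsilyl)oxy]cyclobut-2-en-1-yl]oxy}silane, via lithium enolate 13 (not isolated)
Conditions: (R,R)-HN[CH(CH3)Ph]2, n-BuLi, THF, −78 °C; Me3SiCl (5 equiv, present from the start), then 12, −100 °C; Et3N, pentane, cold aq NaHCO3; filtration through Et3N-deactivated silica, used at once
Reagents that add atoms: chlorotrimethylsilane, C[Si](C)(C)Cl
Why: Enantioselective deprotonation of a prochiral ketone by a C2-symmetric chiral lithium amide with in situ silylation, in which the base chooses between the enantiotopic C8 and C11 methylenes and so makes C12 a stereocentre whose configuration depends on how the base–ketone complex tells the siloxy group from the propargylic chain, while the immediate silylation keeps enolate 13 from expelling silanolate.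

Step 7
Reactants: 14 tert-butyldimethyl{[(1S)-1-(oct-2-yn-1-yl)-3-[(trimethylsilyl)oxy]cyclobut-2-en-1-yl]oxy}silane; 15 bromoform
Product: 18 (4S)-2-bromo-4-[(tert-butyldimethylsilyl)oxy]-4-(oct-2-yn-1-yl)cyclopent-2-en-1-one, via dibromocarbene 16 (not isolated), via dibromobicyclo[2.1.0]pentane adduct 17 (not isolated)
Conditions: 15 (3 equiv), KOC(CH3)3 (1.5 equiv, in portions), pentane, −30 to 0 °C
Reagents that add atoms: none
Why: KOC(CH3)3 deprotonates CHBr3 and loss of bromide gives dibromocarbene 16, which adds in a concerted [2+1] fashion to the C9=C11 bond of 14 to give the 5,5-dibromobicyclo[2.1.0]pentane 17. Driven by release of the bicyclopentane strain, 17 should open at once by the two-electron disrotatory cyclopropyl-to-allyl cation process, the bromide syn to the four-membered ring leaving as C9–C11 breaks, and bromide then removes the trimethylsilyl group from the 2-bromo-1-siloxycyclopentenyl cation to give the α-bromoenone. The closest known reaction type is the dihalocarbene ring expansion of cyclic silyl enol ethers to 2-halocycloalk-2-enones. Ring A (C8–C12) is not closed by a tethered attack but arises by one-carbon expansion of the cyclobutene, C9–C10 and C10–C11 being formed in the cycloaddition and C10 arriving with its bromine and the C10=C11 alkene in place. No stereocentre is created, since the two bridgehead centres of 17 are transient and both faces of attack converge, and C12 is not touched. The step needs chemoselectivity for the enol ether over the C14≡C15 alkyne, which the electrophilic carbene provides by preferring the strained, oxygen-substituted alkene, and it needs the base to spare enol ether and product, which the excess of the more acidic CHBr3, the sparingly soluble alkoxide in pentane and the low temperature should secure.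

Step 8
Reactants: 18 (4S)-2-bromo-4-[(tert-butyldimethylsilyl)oxy]-4-(oct-2-yn-1-yl)cyclopent-2-en-1-one
Product: 19 (4S)-2-bromo-4-[(tert-butyldimethylsilyl)oxy]-4-[(2Z)-oct-2-en-1-yl]cyclopent-2-en-1-one
Conditions: H2 (1 atm), Pd/CaCO3 poisoned with Pb(OAc)2, quinoline, EtOAc, rt, stopped after one equivalent of H2
Reagents that add atoms: none
Why: Lindlar semi-hydrogenation delivers both hydrogens to one face of the alkyne and so gives the Z-alkene, the strongly adsorbed alkyne and the quinoline poison holding back reaction at the C10–Br bond and the enone alkene.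

Step 9
Reactants: 19 (4S)-2-bromo-4-[(tert-butyldimethylsilyl)oxy]-4-[(2Z)-oct-2-en-1-yl]cyclopent-2-en-1-one
Product: 20 (4S)-2-bromo-4-hydroxy-4-[(2Z)-oct-2-en-1-yl]cyclopent-2-en-1-one
Conditions: 48% aq HF, MeCN, 0 °C to rt
Reagents that add atoms: none
Why: Fluoride-driven cleavage of the tertiary silyl ether under acidic, non-nucleophilic conditions leaves the bromoenone and the Z-alkene intact.

Step 10
Reactants: 21 methyl hex-5-enoate; 22 (2E)-but-2-enal
Product: 23 methyl (5E)-7-oxohept-5-enoate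
Conditions: 22 (5 equiv), second-generation Grubbs catalyst RuCl2(=CHPh)(PCy3)(1,3-dimesitylimidazolidin-2-ylidene) (2 mol %), CH2Cl2, 40 °C
Reagents that add atoms: none
Why: Olefin cross-metathesis of a terminal alkene with crotonaldehyde gives the conjugated enal as its thermodynamically preferred E isomer while propene escapes.

Step 11
Reactants: 20 (4S)-2-bromo-4-hydroxy-4-[(2Z)-oct-2-en-1-yl]cyclopent-2-en-1-one; 23 methyl (5E)-7-oxohept-5-enoate
Product: 25 methyl (5E)-7-[(5S)-3-bromo-5-hydroxy-5-[(2Z)-oct-2-en-1-yl]-2-oxocyclopent-3-en-1-yl]-7-hydroxyhept-5-enoate (diastereomer mixture at C7 and C8), via dilithium alkoxide enolate 24 (not isolated)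
Conditions: LiN(i-Pr)2 (2.1 equiv), THF, −78 °C; 23, −78 °C; AcOH, −78 °C
Reagents that add atoms: none
Why: Kinetic aldol addition, in which the second equivalent of base deprotonates C8 (the only enolisable position), the enolate cannot expel the C12 oxygen because that would give a cyclopentadienone, and it adds 1,2 to the enal to form C7–C8, the new centres at C7 and C8 being removed in the next step.

Step 12
Reactants: 25 methyl (5E)-7-[(5S)-3-bromo-5-hydroxy-5-[(2Z)-oct-2-en-1-yl]-2-oxocyclopent-3-en-1-yl]-7-hydroxyhept-5-enoate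
Product: 28 methyl (5E,7E)-7-[(2R)-2-(acetyloxy)-4-bromo-2-[(2Z)-oct-2-en-1-yl]-5-oxocyclopent-3-en-1-ylidene]hept-5-enoate (target), via C7 monoacetate 26 (not isolated), via 12-hydroxy dienone 27 (not isolated)
Conditions: Ac2O, DMAP, Et3N, CH2Cl2, 0 °C to rt
Reagents that add atoms: acetic anhydride, CC(=O)OC(C)=O
Why: Acetylation of the secondary C7 hydroxyl is followed by E1cB loss of acetate to the cross-conjugated dienone, expected to favour the 7E isomer in which C6 points away from the C9 carbonyl oxygen, and DMAP-catalysed acetylation of the tertiary C12 hydroxyl completes the target, any 7Z isomer being removed by chromatography.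

**Compound list**

1 | 3-chloro-2-(chloromethyl)prop-1-ene | C=C(CCl)CCl | starting material
2 | hept-1-yne | CCCCCC#C | starting material
3 | hept-1-yn-1-ylmagnesium chloride | CCCCCC#C[Mg]Cl | intermediate
4 | 2-(chloromethyl)dec-1-en-4-yne | C=C(CCl)CC#CCCCCC | intermediate
5 | 2-(chloromethyl)-2-(oct-2-yn-1-yl)oxirane (racemic) | ClCC1(CC#CCCCCC)CO1 | intermediate
6 | 1,3-dithiane | C1CSCSC1 | starting material
7 | 2-lithio-1,3-dithiane | [Li]C1SCCCS1 | intermediate
8 | lithium 1-chloro-2-(1,3-dithian-2-ylmethyl)dec-4-yn-2-olate (racemic) | [Li]OC(CCl)(CC#CCCCCC)CC1SCCCS1 | intermediate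
9 | lithium 1-chloro-2-[(2-lithio-1,3-dithian-2-yl)methyl]dec-4-yn-2-olate (racemic) | [Li]OC(CCl)(CC#CCCCCC)CC1([Li])SCCCS1 | intermediate
10 | 2-(oct-2-yn-1-yl)-5,9-dithiaspiro[3.5]nonan-2-ol | CCCCCC#CCC1(O)CC2(C1)SCCCS2 | intermediate
11 | tert-butyldimethyl{[2-(oct-2-yn-1-yl)-5,9-dithiaspiro[3.5]nonan-2-yl]oxy}silane | CCCCCC#CCC1(O[Si](C)(C)C(C)(C)C)CC2(C1)SCCCS2 | intermediate
12 | 3-[(tert-butyldimethylsilyl)oxy]-3-(oct-2-yn-1-yl)cyclobutan-1-one | CCCCCC#CCC1(O[Si](C)(C)C(C)(C)C)CC(=O)C1 | intermediate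
13 | lithium (3S)-3-[(tert-butyldimethylsilyl)oxy]-3-(oct-2-yn-1-yl)cyclobut-1-en-1-olate | CCCCCC#CC[C@@]1(O[Si](C)(C)C(C)(C)C)C=C(O[Li])C1 | intermediate
14 | tert-butyldimethyl{[(1S)-1-(oct-2-yn-1-yl)-3-[(trimethylsilyl)oxy]cyclobut-2-en-1-yl]oxy}silane | CCCCCC#CC[C@@]1(O[Si](C)(C)C(C)(C)C)C=C(O[Si](C)(C)C)C1 | intermediate
15 | bromoform (tribromomethane) | BrC(Br)Br | starting material
16 | dibromocarbene | Br[C]Br | intermediate
17 | {[(3S)-5,5-dibromo-3-[(tert-butyldimethylsilyl)oxy]-3-(oct-2-yn-1-yl)bicyclo[2.1.0]pentan-1-yl]oxy}trimethylsilane (both cis-fused diastereomers) | CCCCCC#CC[C@@]1(O[Si](C)(C)C(C)(C)C)C2C(Br)(Br)C2(O[Si](C)(C)C)C1 | intermediate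
18 | (4S)-2-bromo-4-[(tert-butyldimethylsilyl)oxy]-4-(oct-2-yn-1-yl)cyclopent-2-en-1-one | CCCCCC#CC[C@@]1(O[Si](C)(C)C(C)(C)C)C=C(Br)C(=O)C1 | intermediate
19 | (4S)-2-bromo-4-[(tert-butyldimethylsilyl)oxy]-4-[(2Z)-oct-2-en-1-yl]cyclopent-2-en-1-one | CCCCC/C=C\C[C@@]1(O[Si](C)(C)C(C)(C)C)C=C(Br)C(=O)C1 | intermediate
20 | (4S)-2-bromo-4-hydroxy-4-[(2Z)-oct-2-en-1-yl]cyclopent-2-en-1-one | CCCCC/C=C\C[C@@]1(O)C=C(Br)C(=O)C1 | intermediate
21 | methyl hex-5-enoate | COC(=O)CCCC=C | starting material
22 | (2E)-but-2-enal | C/C=C/C=O | starting material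
23 | methyl (5E)-7-oxohept-5-enoate | COC(=O)CCC/C=C/C=O | intermediate
24 | dilithium (3S)-5-bromo-3-[(2Z)-oct-2-en-1-yl]cyclopenta-1,4-diene-1,3-bis(olate) | CCCCC/C=C\C[C@@]1(O[Li])C=C(Br)C(O[Li])=C1 | intermediate
25 | methyl (5E)-7-[(5S)-3-bromo-5-hydroxy-5-[(2Z)-oct-2-en-1-yl]-2-oxocyclopent-3-en-1-yl]-7-hydroxyhept-5-enoate (diastereomer mixture at C7 and C8) | CCCCC/C=C\C[C@@]1(O)C=C(Br)C(=O)C1C(O)/C=C/CCCC(=O)OC | intermediate
26 | methyl (5E)-7-(acetyloxy)-7-[(5S)-3-bromo-5-hydroxy-5-[(2Z)-oct-2-en-1-yl]-2-oxocyclopent-3-en-1-yl]hept-5-enoate (diastereomer mixture at C7 and C8) | CCCCC/C=C\C[C@@]1(O)C=C(Br)C(=O)C1C(OC(C)=O)/C=C/CCCC(=O)OC | intermediate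
27 | methyl (5E,7E)-7-[(2R)-4-bromo-2-hydroxy-2-[(2Z)-oct-2-en-1-yl]-5-oxocyclopent-3-en-1-ylidene]hept-5-enoate | CCCCC/C=C\C[C@@]1(O)C=C(Br)C(=O)/C1=C/C=C/CCCC(=O)OC | intermediate
28 | methyl (5E,7E)-7-[(2R)-2-(acetyloxy)-4-bromo-2-[(2Z)-oct-2-en-1-yl]-5-oxocyclopent-3-en-1-ylidene]hept-5-enoate | CCCCC/C=C\C[C@@]1(OC(C)=O)C=C(Br)C(=O)/C1=C/C=C/CCCC(=O)OC | target

**Step count**

Total: 12 steps. Longest linear sequence: 11 steps (steps 1–9, 11 and 12, from 1 and 2 to 28); step 10 is a one-step side branch.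

**Steps most likely to fail**

Step 7 (key step). tert-Butoxide may attack silicon of the trimethylsilyl enol ether, or degrade the bromoenone, faster than the carbene is captured; the freed enolate can expel silanolate. The fallback sets out from 14 and comes back at 18, and introduces C10 and the bromine separately without strong base. Simmons–Smith cyclopropanation of 14 (Et2Zn, CH2I2, CH2Cl2, 0 °C) should give {[(3S)-3-[(tert-butyldimethylsilyl)oxy]-3-(oct-2-yn-1-yl)bicyclo[2.1.0]pentan-1-yl]oxy}trimethylsilane F1. FeCl3 in DMF at 0 °C opens the siloxycyclopropane oxidatively at the C9–C11 bond to (3S)-4-chloro-3-[(tert-butyldimethylsilyl)oxy]-3-(oct-2-yn-1-yl)cyclopentan-1-one F2, which loses HCl with NaOAc in MeOH to give (4S)-4-[(tert-butyldimethylsilyl)oxy]-4-(oct-2-yn-1-yl)cyclopent-2-en-1-one F3. Nucleophilic epoxidation (H2O2, NaOH, MeOH, 0 °C) then gives (4S)-4-[(tert-butyldimethylsilyl)oxy]-4-(oct-2-yn-1-yl)-6-oxabicyclo[3.1.0]hexan-2-one F4. LiBr with Amberlyst 15 in acetone opens the epoxide at C10 and dehydrates to 18; this bromination does not touch the alkyne.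

Step 6. The siloxy group and the propargylic chain on C12 differ little in steric demand, so discrimination between the enantiotopic C8 and C11 methylenes may be insufficient and the enantiomeric purity low. The fallback sets out from 12 and comes back at 18, replacing asymmetric deprotonation by resolution. LiN(i-Pr)2 with Me3SiCl present (THF, −78 °C) converts 12 through racemic lithium 3-[(tert-butyldimethylsilyl)oxy]-3-(oct-2-yn-1-yl)cyclobut-1-en-1-olate F5 into racemic tert-butyldimethyl{[1-(oct-2-yn-1-yl)-3-[(trimethylsilyl)oxy]cyclobut-2-en-1-yl]oxy}silane F6. The conditions of step 7 take F6 through racemic {[5,5-dibromo-3-[(tert-butyldimethylsilyl)oxy]-3-(oct-2-yn-1-yl)bicyclo[2.1.0]pentan-1-yl]oxy}trimethylsilane F7 to racemic 2-bromo-4-[(tert-butyldimethylsilyl)oxy]-4-(oct-2-yn-1-yl)cyclopent-2-en-1-one F8. Preparative chromatography on a cellulose tris(3,5-dimethylphenylcarbamate) stationary phase then separates 18 from (4R)-2-bromo-4-[(tert-butyldimethylsilyl)oxy]-4-(oct-2-yn-1-yl)cyclopent-2-en-1-one F9, which is set aside.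

Step 8. Hydrogenolysis of the vinylic C10–Br bond and saturation of the C10=C11 alkene on palladium may compete with semi-reduction of the alkyne. The fallback sets out from 12 and comes back at 19, moving the semi-hydrogenation ahead of the halogen. Hydrogenation of 12 over Pd/CaCO3 poisoned with Pb(OAc)2 and quinoline should give 3-[(tert-butyldimethylsilyl)oxy]-3-[(2Z)-oct-2-en-1-yl]cyclobutan-1-one F10. The conditions of step 6 convert F10 through lithium (3S)-3-[(tert-butyldimethylsilyl)oxy]-3-[(2Z)-oct-2-en-1-yl]cyclobut-1-en-1-olate F11 into tert-butyldimethyl{[(1S)-1-[(2Z)-oct-2-en-1-yl]-3-[(trimethylsilyl)oxy]cyclobut-2-en-1-yl]oxy}silane F12. Dibromocarbene, generated as in step 7 but in only slight excess, should then attack the siloxy-substituted cyclobutene in preference to the 1,2-dialkyl alkene and give 19 directly through {[(3S)-5,5-dibromo-3-[(tert-butyldimethylsilyl)oxy]-3-[(2Z)-oct-2-en-1-yl]bicyclo[2.1.0]pentan-1-yl]oxy}trimethylsilane F13.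

**Further compounds**

F1 | step 7 | {[(3S)-3-[(tert-butyldimethylsilyl)oxy]-3-(oct-2-yn-1-yl)bicyclo[2.1.0]pentan-1-yl]oxy}trimethylsilane (both cis-fused diastereomers) | CCCCCC#CC[C@@]1(O[Si](C)(C)C(C)(C)C)C2CC2(O[Si](C)(C)C)C1
F2 | step 7 | (3S)-4-chloro-3-[(tert-butyldimethylsilyl)oxy]-3-(oct-2-yn-1-yl)cyclopentan-1-one (both C4 epimers) | CCCCCC#CC[C@@]1(O[Si](C)(C)C(C)(C)C)C(Cl)CC(=O)C1
F3 | step 7 | (4S)-4-[(tert-butyldimethylsilyl)oxy]-4-(oct-2-yn-1-yl)cyclopent-2-en-1-one | CCCCCC#CC[C@@]1(O[Si](C)(C)C(C)(C)C)C=CC(=O)C1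
F4 | step 7 | (4S)-4-[(tert-butyldimethylsilyl)oxy]-4-(oct-2-yn-1-yl)-6-oxabicyclo[3.1.0]hexan-2-one (both epoxide diastereomers) | CCCCCC#CC[C@@]1(O[Si](C)(C)C(C)(C)C)C2OC2C(=O)C1
F5 | step 6 | racemic lithium 3-[(tert-butyldimethylsilyl)oxy]-3-(oct-2-yn-1-yl)cyclobut-1-en-1-olate | CCCCCC#CCC1(O[Si](C)(C)C(C)(C)C)C=C(O[Li])C1
F6 | step 6 | racemic tert-butyldimethyl{[1-(oct-2-yn-1-yl)-3-[(trimethylsilyl)oxy]cyclobut-2-en-1-yl]oxy}silane | CCCCCC#CCC1(O[Si](C)(C)C(C)(C)C)C=C(O[Si](C)(C)C)C1
F7 | step 6 | racemic {[5,5-dibromo-3-[(tert-butyldimethylsilyl)oxy]-3-(oct-2-yn-1-yl)bicyclo[2.1.0]pentan-1-yl]oxy}trimethylsilane | CCCCCC#CCC1(O[Si](C)(C)C(C)(C)C)C2C(Br)(Br)C2(O[Si](C)(C)C)C1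
F8 | step 6 | racemic 2-bromo-4-[(tert-butyldimethylsilyl)oxy]-4-(oct-2-yn-1-yl)cyclopent-2-en-1-one | CCCCCC#CCC1(O[Si](C)(C)C(C)(C)C)C=C(Br)C(=O)C1
F9 | step 6 | (4R)-2-bromo-4-[(tert-butyldimethylsilyl)oxy]-4-(oct-2-yn-1-yl)cyclopent-2-en-1-one | CCCCCC#CC[C@]1(O[Si](C)(C)C(C)(C)C)C=C(Br)C(=O)C1
F10 | step 8 | 3-[(tert-butyldimethylsilyl)oxy]-3-[(2Z)-oct-2-en-1-yl]cyclobutan-1-one | CCCCC/C=C\CC1(O[Si](C)(C)C(C)(C)C)CC(=O)C1
F11 | step 8 | lithium (3S)-3-[(tert-butyldimethylsilyl)oxy]-3-[(2Z)-oct-2-en-1-yl]cyclobut-1-en-1-olate | CCCCC/C=C\C[C@@]1(O[Si](C)(C)C(C)(C)C)C=C(O[Li])C1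
F12 | step 8 | tert-butyldimethyl{[(1S)-1-[(2Z)-oct-2-en-1-yl]-3-[(trimethylsilyl)oxy]cyclobut-2-en-1-yl]oxy}silane | CCCCC/C=C\C[C@@]1(O[Si](C)(C)C(C)(C)C)C=C(O[Si](C)(C)C)C1
F13 | step 8 | {[(3S)-5,5-dibromo-3-[(tert-butyldimethylsilyl)oxy]-3-[(2Z)-oct-2-en-1-yl]bicyclo[2.1.0]pentan-1-yl]oxy}trimethylsilane (both cis-fused diastereomers) | CCCCC/C=C\C[C@@]1(O[Si](C)(C)C(C)(C)C)C2C(Br)(Br)C2(O[Si](C)(C)C)C1
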